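Readings and results are calculated on assumed constants; scatter was added.

Whether this recipe can stay as charged or needs less solid second nucleophile depends on how the two nucleophiles share the intermediate.

| flask | substrate | first nucleophile | solid second nucleophile | remark | time |
|---|---|---|---|---|---|
| cedar | 20 mM | 24 mM | 10 mM | run made earlier |  |
| larch | 20 mM | 24 mM | 40 mM | run made earlier |  |
| oak | 20 mM | 48 mM | 20 mM | run made earlier |  |
| flask | 20 mM | 24.0 mM | 20.0 mM |  | 20 min |

- cedar (time / min: other capture product / %, target / %, substrate / %): 1.33: 2.1, 6.5, 90.5; 4.00: 6.0, 17.6, 74.3; 8.00: 13.0, 32.3, 53.6; 10.0: 13.4, 37.6, 46.1; 15.0: 17.6, 47.8, 31.1; 20.0: 21.8, 54.2, 21.3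
- larch (time / min: other capture product / %, target / %, substrate / %): 1.50: 2.6, 7.8, 90.0; 2.50: 4.3, 11.7, 82.3; 4.00: 7.7, 16.4, 73.6; 8.00: 17.1, 27.8, 54.7; 12.0: 24.0, 33.7, 40.7; 20.0: 32.6, 42.8, 20.8
- oak (time / min: other capture product / %, target / %, substrate / %): 1.50: 1.1, 9.3, 89.3; 3.00: 3.8, 16.0, 79.5; 6.00: 7.6, 28.5, 62.5; 10.0: 13.1, 39.4, 46.3; 20.0: 19.8, 57.6, 21.5

(each reading ± 0.5 percentage points)

- given per volume of solution although it is solid: solid second nucleophile
- steps that have been proposed: substrate -> intermediate; first nucleophile + intermediate -> target; second nucleophile + intermediate -> other capture product; intermediate -> solvolysis product; solid second nucleophile <-> second nucleophile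
- at the start none of the solid second nucleophile is in solution

1. ratio of other capture product to target at 30 s
2. ratio of other capture product to target at 20 min
3. which of other capture product and target there is more of at 20 min

Both nucleophiles are taken to compete for one intermediate, so each curve can be replaced by its mean, in fractions of the substrate charge. Mean first nucleophile is its start minus half the target formed, and mean dissolved second nucleophile is its mean supply minus half the other capture product formed. The selectivity factor is the product ratio divided by the ratio of those two means: 0.956, read from cedar at 20.0 min, with its small charge taken as dissolved from the outset.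

The flask starts at 1.20 of first nucleophile and is given oak's total of both products, 77.4%. With its whole charge, 1.00, dissolved at once, the ratio at 20 min comes to 0.803. With a mean supply of half that charge, a steady creep, it comes to 0.402. Oak, with the same solid charge, reads as a mean supply of 0.859, nearer the fast extreme. The reckoning here is therefore 0.690, with target ahead. Dissolved second nucleophile starts from nothing, so scaling larch's ratio at 1.50 min in proportion to time gives 0.111 at 30 s.

The forecast gave 0.11 (range 0.05 to 0.25) at 30 s and 0.65 (range 0.55 to 0.76) at 20 min, the latter lower than the 0.690 reckoned here, with target ahead, noting that “the early ratio is nearly independent of solid loading”.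

The flask gives 0.129 at 30 s and 0.706 at 20 min, with target at 44.6% against 31.5% of other capture product.

    substrate → intermediate (k = 0.00128 s⁻¹)
    first nucleophile + intermediate → target (k = 2.58 L mol⁻¹ s⁻¹)
    second nucleophile + intermediate → other capture product (k = 2.42 L mol⁻¹ s⁻¹)
    intermediate → solvolysis product (k = 0.00229 s⁻¹)
    solid second nucleophile ⇌ second nucleophile, rate k5*(cs5 - [second nucleophile]) while solid is left; crystals form when [second nucleophile] > cs5 (solubility = 19.0 mM, k = 0.0105 s⁻¹)

While solid is left, dissolved second nucleophile approaches its solubility of 19 mM with a half-time of 1.10 min, shorter than the 9.0 min half-life of substrate in the flask at 1.18 min. Read through the selectivity factor, the flask's ratio means a mean supply of 0.879.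

With 96 mM of first nucleophile, the same factor and oak's supply give 0.171. That neighbour computes to 0.169, with target at 66.5%.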